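The nine-membered carbocycle is disconnected at the bond between its allylic CH2 (C7) and the sp2 ring carbon C8 that carries the exocyclic methylene beside the cyclobutane. A B-alkyl Suzuki–Miyaura macrocyclisation forms this bond last, on a seco compound in which cyclobutane, pyran and triketone rings are complete, C5 bears a vinyl group and C9 a 1-bromovinyl group. The seco compound is cut out of (−)-caryophyllene oxide: an Eschenmoser–Tanabe fragmentation opens its ring at C6–C7 with C1, C9 and the epoxide intact, a vinyl cuprate then inverts C5 and supplies the new C6 and C7, while the old C6 becomes the pyran CH2 and the old C7 the exocyclic methylene.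

Key step: step 13

Remark: the target has the (1R,9S) cyclobutane of natural caryophyllanes, so (−)-caryophyllene oxide is the matching chiral pool; locants C1–C13 are caryophyllene locants of the compound in question, and the trione ring is numbered C1′–C6′ (C2′ acyl, C4′ gem-dimethyl, C6′ the carbon that is alkylated).

Step 1
Reactants: 1 (−)-caryophyllene oxide
Product: 3 kobusone (4,5-epoxy-13-norcaryophyllan-8-one), via ozonide 2 (not isolated)
Conditions: O3, CH2Cl2, −78 °C; then Me2S, −78 to 23 °C
Reagents that add atoms: ozone, [O-][O+]=O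
Why: Ozonolysis (Criegee mechanism) of the only alkene, the exocyclic C8=C13 methylene, followed by reduction of the ozonide should give the C8 ketone and leave the epoxide and the C1, C4, C5 and C9 stereocentres untouched.

Step 2
Reactants: 3 kobusone
Product: 4 (6Z)-4,5-epoxy-13-norcaryophyll-6-en-8-one
Conditions: IBX (2-iodoxybenzoic acid, 2.5 equiv), DMSO/fluorobenzene, 65 °C
Reagents that add atoms: none
Why: IBX α,β-dehydrogenation of ketones proceeds through the enol and can only introduce the C6=C7 double bond, because enolisation towards C9 would place an exocyclic double bond on the cyclobutane; C9 should remain the more stable trans ring fusion.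

Step 3
Reactants: 4 epoxy enone
Product: 5 4,5:6,7-diepoxy-13-norcaryophyllan-8-one
Conditions: 30% H2O2, NaOH (cat.), MeOH, 0 °C
Reagents that add atoms: hydrogen peroxide, OO
Why: Weitz–Scheffer nucleophilic epoxidation: hydroperoxide adds to the enone β-carbon C6 and the enolate closes the oxirane, leaving the isolated C4–C5 epoxide alone; the configuration at C6/C7 is irrelevant because both centres are erased in step 4.

Step 4
Reactants: 5 diepoxy ketone
Product: 8 epoxy alcohol [(2R,3R)-3-{2-[(1R,2S)-2-ethynyl-4,4-dimethylcyclobutyl]ethyl}-3-methyloxiran-2-yl]methanol, via tosylhydrazone 6 (not isolated), via alkynal 7 (not isolated)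
Conditions: TsNHNH2 (1.1 equiv), CH2Cl2/AcOH (4:1), −20 to 10 °C; then NaHCO3 wash, NaBH4, MeOH, −20 °C
Reagents that add atoms: none
Why: Eschenmoser–Tanabe fragmentation: the tosylhydrazone opens the α,β-epoxide to an alkoxy azoalkene that cleaves the C6–C7 bond with loss of N2 and sulfinate, which should unzip the nine-membered ring into the C8≡C7 terminal alkyne and the C6 aldehyde while C1, C9 and the C4–C5 epoxide are untouched; borohydride then reduces the sensitive glycidic aldehyde.

Step 5
Reactants: 8 epoxy alcohol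
Product: 9 (2S,3R)-2-ethenyl-5-[(1R,2S)-2-ethynyl-4,4-dimethylcyclobutyl]-3-methylpentane-1,3-diol
Conditions: CH2=CHMgBr (6 equiv), CuI (0.5 equiv), THF, −40 to −15 °C
Reagents that add atoms: vinylmagnesium bromide, C=C[Mg]Br
Why: Copper-catalysed Grignard (cuprate) opening of a 2,3-epoxy alcohol occurs by SN2 attack at the secondary carbon C5 because C4 is fully substituted, so C5 is set with inversion while the C4 tertiary alcohol keeps the epoxide configuration; the alkyne is masked in situ as its magnesium acetylide.

Step 6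
Reactants: 9 diol
Product: 10 1,3-bis(triethylsilyl) ether of 9
Conditions: TESOTf (2.5 equiv), 2,6-lutidine, CH2Cl2, −78 to 0 °C
Reagents that add atoms: triethylsilyl trifluoromethanesulfonate, CC[Si](CC)(CC)OS(=O)(=O)C(F)(F)F
Why: A silyl triflate with a hindered pyridine base should silylate both the primary and the hindered tertiary hydroxyl without touching the alkyne or the alkene.

Step 7
Reactants: 10 bis-silyl ether
Product: 12 1,3-bis(triethylsilyl) ether of (2S,3R)-5-[(1R,2S)-2-(1-bromoethenyl)-4,4-dimethylcyclobutyl]-2-ethenyl-3-methylpentane-1,3-diol, via alkenylborane 11 (not isolated)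
Conditions: B-bromo-9-BBN (1.2 equiv), CH2Cl2, 0 °C; then AcOH, 0 to 23 °C
Reagents that add atoms: B-bromo-9-borabicyclo[3.3.1]nonane, BrB1C2CCCC1CCC2
Why: Haloboration: B–Br adds syn and Markovnikov across the terminal alkyne only (Br to the internal carbon C8, boron to the terminal carbon), and protodeboronation with acetic acid leaves the 2-bromo-1-alkene; the vinyl group does not react with the haloborane.

Step 8
Reactants: 12 bromoalkene
Product: 13 (2R,3R)-5-[(1R,2S)-2-(1-bromoethenyl)-4,4-dimethylcyclobutyl]-2-ethenyl-3-methyl-3-(triethylsilyloxy)pentanal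
Conditions: (COCl)2, DMSO, CH2Cl2, −78 to −35 °C; then Et3N, −78 to 0 °C
Reagents that add atoms: none
Why: Under Swern conditions a primary triethylsilyl ether is cleaved by the chlorosulfonium salt and oxidised directly to the aldehyde whereas the tertiary silyl ether cannot react, and the cold amine step limits enolisation of the α-stereocentre C5.

Step 9
Reactants: 14 phloroglucinol
Product: 15 2-methyl-1-(2,4,6-trihydroxyphenyl)propan-1-one
Conditions: isobutyryl chloride, AlCl3, CH2Cl2/MeNO2, 0 to 40 °C
Reagents that add atoms: isobutyryl chloride, CC(C)C(Cl)=O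
Why: Friedel–Crafts C-acylation of the very electron-rich arene should stop at the mono-ketone because the chelated acyl group deactivates the ring.

Step 10
Reactants: 15 acylphloroglucinol
Product: 16 2-isobutyryl-4,4-dimethylcyclohexane-1,3,5-trione
Conditions: MeI (2.1 equiv), NaOMe, MeOH, 0 to 23 °C
Reagents that add atoms: iodomethane, CI
Why: Base-mediated C-methylation of the acylphloroglucinolate twice at the same ring carbon is a dearomatising alkylation that should give the gem-dimethyl trione, over-methylation being limited by the stoichiometry.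

Step 11
Reactants: 13 aldehyde, 16 trione
Product: 18 2′-isobutyryl-4′,4′-dimethyl-6′-alkylcyclohexane-1′,3′,5′-trione whose alkyl group is the (2R,3R)-5-[(1R,2S)-2-(1-bromoethenyl)-4,4-dimethylcyclobutyl]-2-ethenyl-3-methyl-3-(triethylsilyloxy)pentyl chain, via alkylidene 17 (not isolated)
Conditions: Hantzsch ester (1.2 equiv), L-proline (10 mol%), CH2Cl2, 23 °C
Reagents that add atoms: none
Why: Three-component reductive alkylation: Knoevenagel condensation at C6′, the only free CH of the trione, gives an alkylidene-trione that is reduced at once by conjugate hydride transfer from the Hantzsch ester, and no base strong enough to enolise the aldehyde α-stereocentre C5 is present.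

Step 12
Reactants: 18 alkylated trione
Product: 20 (2R,3R)-2-{2-[(1R,2S)-2-(1-bromoethenyl)-4,4-dimethylcyclobutyl]ethyl}-3-ethenyl-5-hydroxy-6-isobutyryl-2,8,8-trimethyl-3,4-dihydro-2H-chromen-7(8H)-one, via alcohol 19 (not isolated)
Conditions: TsOH·H2O (0.3 equiv), CH2Cl2, 0 to 30 °C
Reagents that add atoms: none
Why: Acid removes the silyl group by attack at silicon, and the tertiary hydroxyl then adds to the free vinylogous-acid carbon C5′ (the C1′ and C3′ oxygens are tied up in the hydrogen-bonded acyl-enol unit) and water is lost; this addition–elimination should close the pyran without breaking the C4–O bond, so C4 keeps its configuration.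

Step 13
Reactants: 20 seco bromide
Product: 22 target CNP0497637.2, via alkylborane 21 (not isolated)
Conditions: 9-BBN dimer (3 equiv B–H), THF, 0 to 23 °C; then syringe-pump addition to Pd(dppf)Cl2 (0.2 equiv), AsPh3 (0.4 equiv), Cs2CO3, DMF/THF/H2O, 1 mM, 50 °C
Reagents that add atoms: none
Why: 9-BBN adds anti-Markovnikov to the monosubstituted vinyl group (the first equivalent only caps the acidic enol as its borinate), zerovalent palladium inserts into the C8–Br bond, base-assisted transmetalation transfers the primary alkyl group and reductive elimination forms the C7–C8 bond. The closest known reaction type is the B-alkyl Suzuki–Miyaura macrocyclisation used to close medium and large carbocycles. The nine-membered ring is closed by intramolecular C(sp3)–C(sp2) coupling through a ten-membered palladacycle, and the exocyclic methylene is delivered directly because C8 stays sp2. No stereocentre is formed: C1 and C9 come from the chiral pool, C4 from the epoxide and C5 from the cuprate opening, and none can epimerise under the conditions. The step needs chemoselective hydroboration and ring closure in preference to oligomerisation. The 1-bromovinyl group is inert to 9-BBN because it is 1,1-disubstituted and electron-poor, and high dilution with slow addition, together with the vicinal trans side chains on the pyran and the trans-cyclobutane, should hold the two termini close.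

Compound list
1 | (−)-caryophyllene oxide, (1R,4R,5R,9S)-4,5-epoxycaryophyll-8(13)-ene | C=C1CC[C@H]2O[C@]2(C)CC[C@@H]3[C@@H]1CC3(C)C | starting material
2 | ozonide of 1 (1,2,4-trioxolane spiro-fused at C8, C8 unassigned) | C1OC2(OO1)CC[C@H]3O[C@]3(C)CC[C@@H]4[C@@H]2CC4(C)C | intermediate
3 | kobusone, (1R,4R,5R,9S)-4,5-epoxy-13-norcaryophyllan-8-one | O=C1CC[C@H]2O[C@]2(C)CC[C@@H]3[C@@H]1CC3(C)C | intermediate
4 | (1R,4R,5R,6Z,9S)-4,5-epoxy-13-norcaryophyll-6-en-8-one | O=C1/C=C\[C@H]2O[C@]2(C)CC[C@@H]3[C@@H]1CC3(C)C | intermediate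
5 | (1R,4R,5R,9S)-4,5:6,7-diepoxy-13-norcaryophyllan-8-one (new C6/C7 epoxide unassigned, erased in step 4) | O=C1C4OC4[C@H]2O[C@]2(C)CC[C@@H]3[C@@H]1CC3(C)C | intermediate
6 | N-tosylhydrazone of 5 | Cc1ccc(cc1)S(=O)(=O)NN=C1C4OC4[C@H]2O[C@]2(C)CC[C@@H]3[C@@H]1CC3(C)C | intermediate
7 | (2S,3R)-3-{2-[(1R,2S)-2-ethynyl-4,4-dimethylcyclobutyl]ethyl}-3-methyloxirane-2-carbaldehyde | C#C[C@H]1CC(C)(C)[C@@H]1CC[C@@]1(C)O[C@@H]1C=O | intermediate
8 | [(2R,3R)-3-{2-[(1R,2S)-2-ethynyl-4,4-dimethylcyclobutyl]ethyl}-3-methyloxiran-2-yl]methanol | C#C[C@H]1CC(C)(C)[C@@H]1CC[C@@]1(C)O[C@@H]1CO | intermediate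
9 | (2S,3R)-2-ethenyl-5-[(1R,2S)-2-ethynyl-4,4-dimethylcyclobutyl]-3-methylpentane-1,3-diol | C#C[C@H]1CC(C)(C)[C@@H]1CC[C@@](C)(O)[C@@H](C=C)CO | intermediate
10 | 1,3-bis(triethylsilyl) ether of 9 | C#C[C@H]1CC(C)(C)[C@@H]1CC[C@@](C)(O[Si](CC)(CC)CC)[C@@H](C=C)CO[Si](CC)(CC)CC | intermediate
11 | (Z)-2-bromoalkenyl-9-BBN adduct of 10 (Br on the carbon attached to the cyclobutane) | Br/C(=C\B1C2CCCC1CCC2)[C@H]1CC(C)(C)[C@@H]1CC[C@@](C)(O[Si](CC)(CC)CC)[C@@H](C=C)CO[Si](CC)(CC)CC | intermediate
12 | 1,3-bis(triethylsilyl) ether of (2S,3R)-5-[(1R,2S)-2-(1-bromoethenyl)-4,4-dimethylcyclobutyl]-2-ethenyl-3-methylpentane-1,3-diol | C=C(Br)[C@H]1CC(C)(C)[C@@H]1CC[C@@](C)(O[Si](CC)(CC)CC)[C@@H](C=C)CO[Si](CC)(CC)CC | intermediate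
13 | (2R,3R)-5-[(1R,2S)-2-(1-bromoethenyl)-4,4-dimethylcyclobutyl]-2-ethenyl-3-methyl-3-(triethylsilyloxy)pentanal | C=C(Br)[C@H]1CC(C)(C)[C@@H]1CC[C@@](C)(O[Si](CC)(CC)CC)[C@@H](C=C)C=O | intermediate
14 | phloroglucinol (benzene-1,3,5-triol) | Oc1cc(O)cc(O)c1 | starting material
15 | 2-methyl-1-(2,4,6-trihydroxyphenyl)propan-1-one | CC(C)C(=O)c1c(O)cc(O)cc1O | intermediate
16 | 2-isobutyryl-4,4-dimethylcyclohexane-1,3,5-trione (drawn as the dihydroxy-dienone tautomer) | CC(C)C(=O)C1=C(O)C(C)(C)C(O)=CC1=O | intermediate
17 | Knoevenagel alkylidene of 13 at C6′ of 16 (alkene geometry unassigned) | C=C(Br)[C@H]1CC(C)(C)[C@@H]1CC[C@@](C)(O[Si](CC)(CC)CC)[C@@H](C=C)C=C1C(=O)C(C)(C)C(=O)C(C(=O)C(C)C)=C1O | intermediate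
18 | C6′-alkylated trione, tertiary triethylsilyl ether (side chain 2R,3R) | C=C(Br)[C@H]1CC(C)(C)[C@@H]1CC[C@@](C)(O[Si](CC)(CC)CC)[C@@H](C=C)CC1=C(O)C(C)(C)C(=O)C(C(=O)C(C)C)=C1O | intermediate
19 | C6′-alkylated trione with free tertiary alcohol | C=C(Br)[C@H]1CC(C)(C)[C@@H]1CC[C@@](C)(O)[C@@H](C=C)CC1=C(O)C(C)(C)C(=O)C(C(=O)C(C)C)=C1O | intermediate
20 | (2R,3R)-2-{2-[(1R,2S)-2-(1-bromoethenyl)-4,4-dimethylcyclobutyl]ethyl}-3-ethenyl-5-hydroxy-6-isobutyryl-2,8,8-trimethyl-3,4-dihydro-2H-chromen-7(8H)-one | C=C[C@H]1CC2=C(O[C@]1(C)CC[C@@H]1[C@@H](C(Br)=C)CC1(C)C)C(C)(C)C(=O)C(C(=O)C(C)C)=C2O | intermediate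
21 | C7 alkyl-9-BBN derivative of 20 with the enol capped as its 9-BBN borinate | C(C[C@H]1CC2=C(O[C@]1(C)CC[C@@H]1[C@@H](C(Br)=C)CC1(C)C)C(C)(C)C(=O)C(C(=O)C(C)C)=C2OB3C4CCCC3CCC4)B5C6CCCC5CCC6 | intermediate
22 | target CNP0497637.2 (1R,4R,5S,9S in caryophyllene locants) | C=C1CC[C@H]2CC3=C(O[C@]2(C)CC[C@@H]2[C@@H]1CC2(C)C)C(C)(C)C(=O)C(C(=O)C(C)C)=C3O | target

Total step count: 13 (11 in the main line from 1, 2 for the trione 16).
Longest linear sequence: 11 steps (steps 1–8 and 11–13).

Steps most likely to fail

Step 13. Transmetalation from the alkylborane to the alkenylpalladium species may be slower than protodeboronation or β-hydride elimination at the dilution needed, and intermolecular coupling may outrun closure of the strained nine-membered ring. The fallback sets out from 20 and comes back at 22. Hydroboration of the vinyl group followed by oxidation (9-BBN; NaBO3) should give the primary alcohol F1, and Appel iodination (I2, PPh3, imidazole) the primary iodide F2. An intramolecular nickel-catalysed reductive cross-electrophile coupling of the alkyl iodide with the alkenyl bromide (NiBr2·glyme, 4,4′-di-tert-butyl-2,2′-bipyridine, manganese powder, DMA, slow addition) would then close the same C7–C8 bond through an alkyl radical and an alkenylnickel species, without any organoboron intermediate, to give 22.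

Step 12. Ionisation of the tertiary C4–O bond in acid (scrambling of C4 or elimination) may compete, and the hydroxyl may add to C1′ instead of C5′, which would give the regioisomeric vinylogous ester. The fallback sets out from 18 and comes back at 20. Sulfonylation of the free C5′ enol hydroxyl (TsCl, Et3N, CH2Cl2, −20 °C) should give the vinylogous tosylate F3, whose constitution can be checked before the ring is closed. Fluoride (TBAF, THF, 0 °C) then frees the tertiary alkoxide, which displaces the tosylate by base-mediated addition–elimination at C5′ and gives 20 without a cationic intermediate.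

Step 11. Migration of the vinyl double bond into conjugation with the aldehyde, or β-elimination of the silanolate, may be faster than condensation of the hindered aldehyde, with loss of the C5 stereocentre. The fallback sets out from 12 and comes back at 22. The vinyl group is first converted to the primary pinacol boronate F4 by iridium-catalysed hydroboration with pinacolborane ([Ir(cod)Cl]2, dppe, CH2Cl2), so that the aldehyde F5 obtained by Swern oxidation is no longer β,γ-unsaturated. Reductive alkylation of 16 with F5 (Hantzsch ester, L-proline) should give the alkylated trione F6, and TsOH·H2O closes the pyran to the boronate F7. An intramolecular Suzuki–Miyaura coupling of the alkyl pinacol boronate with the bromoalkene (Pd(OAc)2, RuPhos, K3PO4, toluene/H2O, high dilution) then gives 22.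

Further compounds
F1 | step 13 | primary alcohol from hydroboration–oxidation of the vinyl group of 20 | OCC[C@H]1CC2=C(O[C@]1(C)CC[C@@H]1[C@@H](C(Br)=C)CC1(C)C)C(C)(C)C(=O)C(C(=O)C(C)C)=C2O
F2 | step 13 | primary iodide from F1 | ICC[C@H]1CC2=C(O[C@]1(C)CC[C@@H]1[C@@H](C(Br)=C)CC1(C)C)C(C)(C)C(=O)C(C(=O)C(C)C)=C2O
F3 | step 12 | vinylogous tosylate of 18 at the C5′ oxygen | C=C(Br)[C@H]1CC(C)(C)[C@@H]1CC[C@@](C)(O[Si](CC)(CC)CC)[C@@H](C=C)CC1=C(OS(=O)(=O)c2ccc(C)cc2)C(C)(C)C(=O)C(C(=O)C(C)C)=C1O
F4 | step 11 | primary pinacol boronate from hydroboration of the vinyl group of 12 | C=C(Br)[C@H]1CC(C)(C)[C@@H]1CC[C@@](C)(O[Si](CC)(CC)CC)[C@@H](CCB2OC(C)(C)C(C)(C)O2)CO[Si](CC)(CC)CC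
F5 | step 11 | aldehyde from Swern oxidation of F4 | C=C(Br)[C@H]1CC(C)(C)[C@@H]1CC[C@@](C)(O[Si](CC)(CC)CC)[C@@H](CCB2OC(C)(C)C(C)(C)O2)C=O
F6 | step 11 | C6′-alkylated trione from F5 and 16 | C=C(Br)[C@H]1CC(C)(C)[C@@H]1CC[C@@](C)(O[Si](CC)(CC)CC)[C@@H](CCB2OC(C)(C)C(C)(C)O2)CC1=C(O)C(C)(C)C(=O)C(C(=O)C(C)C)=C1O
F7 | step 11 | pyran boronate (analogue of 20 with CH2CH2Bpin at C5) | CC1(C)OB(CC[C@H]2CC3=C(O[C@]2(C)CC[C@@H]2[C@@H](C(Br)=C)CC2(C)C)C(C)(C)C(=O)C(C(=O)C(C)C)=C3O)OC1(C)C
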